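Amounts came first. In beta the partner charge was 48.9% of the starting material and product stopped near 44%, a gap of 4.9 percentage points. The protic impurity is 5.00% of the starting material charge, so I took it to spend one partner each. With equal charges the usable partner is then 95.0% of the charge, and I worked with the fraction left, not the fraction made.

| setting | gamma | beta | zeta | theta | dusk | midnight | dawn | spring |
|---|---|---|---|---|---|---|---|---|
| starting material | 0.045 M | 0.045 M | 0.045 M | 0.045 M | 0.045 M | 0.045 M (fed, over 1.50 h) | 0.045 M | 0.045 M |
| partner | 0.045 M | 0.022 M | 0.090 M | 0.045 M | 0.0450 M | 0.0450 M | 0.0450 M (fed, over 1.50 h) | 0.0450 M |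
| protic impurity | 2.25 mM | 2.25 mM | 2.25 mM | 2.25 mM | 2.25 mM | 2.25 mM | 2.25 mM | 2.25 mM |
| initiator | 0.33 mM | 0.33 mM | 0.33 mM | 0.49 mM | 0.33 mM | 0.33 mM | 0.33 mM | 0.33 mM |
| remark | run made earlier | run made earlier | run made earlier | run made earlier | a closed flask charged with all of it at once and left for 1.5 h | all but starting material at the start; starting material goes in evenly over 1.50 h, the run ends at 1.5 h | all but partner at the start; partner goes in evenly over 1.50 h, the run ends at 1.5 h | one stirred flow tank at steady state, fed with the mixture as stated, mean residence time 1.5 h |
| time |  |  |  |  | 1.5 h | 1.5 h | 1.5 h |  |

- gamma (time / min: product / %, starting material / %): 15.0: 68, 32; 25.0: 83, 18; 40.0: 90, 10; 50.0: 93, 5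
- beta (time / min: product / %, starting material / %): 15.0: 31, 70; 40.0: 39, 61; 80.0: 43, 55; 120: 44, 55
- zeta (time / min: product / %, starting material / %): 25.0: 97, 0; 50.0: 103, 2; 80.0: 99, 0; 120: 100, 3
- theta (time / min: product / %, starting material / %): 15.0: 75, 24; 40.0: 93, 4; 80.0: 96, 5; 120: 94, 6

(scatter of a reading: 2 percentage points)

- percent here means starting material units held: one ended chains A counts as two
- the stated concentrations are those of everything mixed, before any reaction; amounts are the same in each set-up
- steps under discussion: partner + protic impurity -> quenched reagent; starting material + initiating radical -> chain carrier; initiator -> 2 initiating radical; 2 chain carrier -> ended chains A; 2 partner -> homo dimer; 2 initiating radical -> ended chains B; partner + chain carrier -> product + initiating radical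
- the feed brings no volume worth counting
- the earlier runs were made in a closed, stirred flask

- the set-up with the highest amount of product at the outlet or at the end, in percent of the starting material put in ("none" if the first two lie within 2 percentage points) (dusk / midnight / dawn / spring / none)
- amount of product at the outlet or at the end, in percent of the starting material put in, dusk
- amount of product at the outlet or at the end, in percent of the starting material put in, midnight
- amount of product at the outlet or at the end, in percent of the starting material put in, dawn
- amount of product at the outlet or at the end, in percent of the starting material put in, spring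

I read the gamma table row by row, taking product from that ceiling. The first row leaves 27.0% at 15.0 min, which gives a pseudo-first-order constant for partner of 0.0839 min⁻¹. The second leaves 12.0% at 25.0 min, which gives 0.0828 min⁻¹, and I kept that reading. The third row leaves 5.00% at 40.0 min, and its gap to the reckoned 3.46% is 1.5 points, less than the scatter of 2 points. The first beta row, against its own plateau, reads 0.0813 min⁻¹, although beta held twice the starting material per partner, so I left starting material out of the constant.

Over 1.50 h that makes 7.45 lifetimes of partner. I called this the partner count, the constant times the time.

Dusk runs through that count and leaves 0.0553% of the charge as partner, so I reckoned 95.0% product. In dawn, fed evenly, partner stands where use equals feed, at one over the count: 13.4% left, so 81.6% product. In spring the left fraction is the ceiling over one plus the count, 11.2%, so 83.8% product.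

The forecast gave 94% for dusk, 90% for midnight, 81% for dawn and 83% for spring, with dusk best. Its dusk, dawn and spring each stood lower than mine. Its words on dawn were: “Dawn: partner steady at about 13%, so about 81%.”

The flasks gave 94.1% in dusk, 86.5% in midnight, 81.9% in dawn and 83.9% in spring, and dusk was best.

    partner + protic impurity → quenched reagent (k = 1.00 M⁻¹ s⁻¹)
    starting material + initiating radical → chain carrier (k = 1.40 × 10⁶ M⁻¹ s⁻¹)
    initiator → 2 initiating radical (k = 8.10 × 10⁻⁶ s⁻¹)
    2 chain carrier → ended chains A (k = 2.60 × 10⁶ M⁻¹ s⁻¹)
    2 partner → homo dimer (k = 3.00 × 10⁻⁴ M⁻¹ s⁻¹)
    2 initiating radical → ended chains B (k = 3.30 × 10⁸ M⁻¹ s⁻¹)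
    partner + chain carrier → product + initiating radical (k = 46000 M⁻¹ s⁻¹)

The neighbour was dawn with 0.11 M of starting material and the other charges held. The count holds no starting material, so I kept 13.4% of partner left and 81.6% of the partner charge turned into product. Set against the larger starting material, that is 33.4%. That flask stood at 12.8% of partner and gave 33.6% product, with 66.4% of its starting material still there at 1.50 h.

The earlier runs and the new flask stem from a simulated flask on assumed constants; noise was put on by code.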